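I decided to drop the assumption that every substrate lost reached a product, and to reckon the north-west flask by its reagent budget.

| setting | north-west | south | flask |
|---|---|---|---|
| substrate | 1 mM | 1 mM | 1.0 mM |
| reagent | 1.2 equiv | 1.8 equiv | 1.20 equiv |
| remark | the very flask that is asked about, followed so far | run made earlier |  |
| time |  |  | 2.5 min |

| run | time / s | substrate / % | single product / % |
|---|---|---|---|
| north-west | 10.0 | 74 | 10 |
| north-west | 25.0 | 49 | 16 |
| north-west | 50.0 | 25 | 15 |
| north-west | 80.0 | 14 | 12 |
| south | 10.0 | 69 | 15 |
| south | 12.0 | 63 | 15 |
| south | 25.0 | 39 | 17 |
| south | 60.0 | 15 | 11 |

(readings scatter by 1.5 percentage points)

- a reading or a percentage of triple product counts all its forms, free or not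

1. how much substrate there is at 2.5 min, in percent of the substrate charged
2. how much single product there is at 2.5 min, in percent of the substrate charged
3. how much double product there is at 2.5 min, in percent of the substrate charged
4. how much triple product there is at 2.5 min, in percent of the substrate charged

At 80.0 s in the north-west run, substrate and single product left 74.0% unread. As double product, that needed reagent of 160% of the substrate charged, yet 1.2 equiv went in. So I took part of the substrate to leave without reagent.

I took pseudo-first-order constants at 25.0 s: 0.0285 /s north-west and 0.0377 /s south. Scaled by charge, their gap made the reagent term 0.0183 /s, leaving 0.0103 /s. But reagent fell during the north-west run. That split implied 41.1% of the charge spent by then, so the mean reagent was lower and the remainder rose to 0.0140 /s. One more round gave the reagent-free rate constant 0.0130 /s, which is 45.6% of the north-west constant at 25.0 s.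

Running the last substrate reading down at that constant, I expected 5.63% substrate at 2.5 min. If that early share held to the end, single, double and triple product together would hold 51.4%.

The forecast differed: substrate 6%, single product 7%, double product 35%, triple product 52%, the split “largely a guess, leaning towards triple”.

The flask gave substrate 6.71%, single product 7.06%, double product 24.2% and triple product 9.49%, so the three products held 40.8%.

    reagent + single product → double product (k = 31.0 /M/s)
    substrate ⇌ dormant form (K = 8.30, k = 0.0170 /s)
    reagent + triple product ⇌ idle adduct, settled at all times (K = 380 /M)
    reagent + double product → triple product (k = 7.30 /M/s)
    substrate + reagent → single product (k = 13.0 /M/s)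

The dormant form held 52.5%, which is 56.3% of the substrate lost by then, above the early share of 45.6% that I had carried forward. At 2.50 min, the forward step to dormant form alone gave substrate a half-life of 0.68 min, against 2.5 min by the step with reagent. For the neighbour with a quarter of the substrate at the same equivalents, I scaled the reagent term by that factor, so 0.0130 /s gives a share of 77.0%, if it holds to the end. That flask held 71.0% dormant form, 79.8% of its lost substrate.

The data stem from a simulated flask for substances that don't exist, and the scatter is random.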